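**Retrosynthetic overview**
- Locants used throughout (not IUPAC): bicyclo[3.2.1]octane with C1 (allyl bridgehead), C2H2, C3H(OMe), C4=O, C5 (OMe bridgehead), C6H(aryl), C7H(Me), C8H(OH). The five-membered ring is C1–C7–C6–C5–C8 and the six-membered ring is C1–C2–C3–C4–C5–C8. Ar = 3-(tert-butyldimethylsilyloxy)-4-methoxyphenyl.
- Feature: in the five-membered ring the oxygenated pair C5 (OMe)–C8 (carbonyl level) sits next to the pair C6 (aryl)–C7 (methyl). This is a methoxyketene unit C5=C8=O laid across an (E)-propenylarene; the fifth ring atom C1 is inserted afterwards into the temporary C7–C8 bond.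
- Disconnections, backwards: ArO–H from ArO–Si; C1–allyl from C1–I from C1–CO2Bn (bridgehead radical); C3–H from hydrogenation of a C2=C3 enol ether; C8–OH from ketone reduction plus aldolate equilibration; six-membered ring from Michael (C1–C2) and aldol (C4–C5) bonds with 2-methoxyacrolein; C1 from diazoacetate insertion; C5–C6 and C7–C8 from a keteniminium [2+2].
- Order of ring formation: four-membered ring (step 4), five-membered ring by one-carbon expansion (step 5), six-membered ring closing the bicycle (step 7).

Key step: step 4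

The auxiliary enantiomer is chosen to give the (3S,4R) series drawn for 10; the sense must be checked on the first batch, and both enantiomers of the amine are commercial.

**Step 1**
Reactants: 1 5-bromo-2-methoxyphenol; 2 (E)-prop-1-enylboronic acid pinacol ester
Product: 3 (E)-2-methoxy-5-(prop-1-enyl)phenol
Conditions: PdCl2(dppf) (cat.), K2CO3, 1,4-dioxane/H2O, 80 °C
Reagents that add atoms: none
Why: Suzuki–Miyaura coupling of an aryl bromide with an alkenylboronate goes with retention of alkene geometry and tolerates the free phenol, so the E-propenyl group is installed without an isomerisation step.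

**Step 2**
Reactants: 3 (E)-2-methoxy-5-(prop-1-enyl)phenol
Product: 4 tert-butyl{2-methoxy-5-[(E)-prop-1-enyl]phenoxy}dimethylsilane
Conditions: TBSCl, imidazole, DMF, 23 °C
Reagents that add atoms: tert-butyldimethylsilyl chloride, CC(C)(C)[Si](C)(C)Cl
Why: Imidazole-mediated silylation of a phenol; the silyl ether keeps the phenol from quenching the cationic and radical steps that follow.

**Step 3**
Reactants: 5 methoxyacetyl chloride; 6 trans-2,5-dimethylpyrrolidine
Product: 7 1-(trans-2,5-dimethylpyrrolidin-1-yl)-2-methoxyethan-1-one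
Conditions: aq. NaOH, CH2Cl2, 0 °C
Reagents that add atoms: none
Why: Schotten–Baumann acylation of a secondary amine by an acid chloride, which leaves the stereocentres of the auxiliary untouched.

**Step 4**
Reactants: 7 1-(trans-2,5-dimethylpyrrolidin-1-yl)-2-methoxyethan-1-one (enantiomer giving the drawn configuration of 10); 4 tert-butyl{2-methoxy-5-[(E)-prop-1-enyl]phenoxy}dimethylsilane
Product: 10 (2S,3S,4R)-3-Ar-2-methoxy-4-methylcyclobutan-1-one, via keteniminium triflate 8 (not isolated), via cyclobutaniminium triflate 9 (not isolated)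
Conditions: Tf2O, 2,6-di-tert-butyl-4-methylpyridine, CH2Cl2, −40 → 0 °C; then H2O, aq. NaHCO3, 23 °C
Reagents that add atoms: water, O (carbonyl oxygen of 10); trifluoromethanesulfonic anhydride, O=S(=O)(OS(=O)(=O)C(F)(F)F)C(F)(F)F (triflate counter-ion of 8 and 9 only)
Why: Free methoxyketene would oligomerise faster than it adds to a styrene and carries no chirality, so the C5=C8 unit is used as its keteniminium salt 8, made in the flask from amide 7 and Tf2O. The electrophilic central carbon of 8 (C8) is attacked by the more nucleophilic CHMe carbon (C7) of the p-methoxy-activated alkene 4, the benzylic cation formed at C6 is captured by the enamine carbon C5 (a stepwise polar [2+2]), and water then hydrolyses iminium 9 to ketone 10 with release of the auxiliary. The closest known reaction type is the keteniminium–alkene [2+2] cycloaddition to cyclobutanones, including its asymmetric form with amides of C2-symmetric trans-2,5-dimethylpyrrolidine and cycloadditions of oxygen-substituted keteniminium salts. The four-membered ring is closed by intermolecular two-bond annulation, C7–C8 first and C5–C6 second by collapse of the 1,4-dipole. C6 and C7 should come out trans because the E geometry is carried over (closure outruns C6–C7 rotation and trans is also the more stable arrangement), their absolute configuration is fixed in the first bond formation by the pyrrolidine methyl groups, which block one approach of the alkene to the keteniminium, and C5 settles trans to the aryl group during hydrolysis and is planarised again in step 7 in any case. The step needs C8-to-C7 regiochemistry, secured by the polarity of the electron-rich styrene, and facial control, secured by the auxiliary; enantiomeric purity can be raised by crystallisation of 10 or 12 if required.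

**Step 5**
Reactants: 10 (2S,3S,4R)-3-Ar-2-methoxy-4-methylcyclobutan-1-one; 11 benzyl diazoacetate
Product: 12 benzyl (1S,3S,4S,5R)-4-Ar-3-methoxy-5-methyl-2-oxocyclopentane-1-carboxylate (keto form drawn; enol and C1/C3 epimers equilibrate)
Conditions: BF3·OEt2, CH2Cl2, −78 → −30 °C
Reagents that add atoms: none
Why: Lewis-acid-promoted diazoacetate ring expansion (Tiffeneau–Demjanov type) of a strained cyclobutanone, in which the diazo carbon adds to the activated C8 carbonyl and C7 migrates with retention in preference to the inductively deactivated methoxy-bearing C5, so that C1 enters between C8 and C7 as a β-keto ester carbon whose configuration need not be fixed.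

**Step 6**
Reactants: 13 methoxyacetaldehyde; 14 formaldehyde
Product: 15 2-methoxyprop-2-enal (2-methoxyacrolein)
Conditions: 37% aq. HCHO, pyrrolidine (cat.), EtCO2H (cat.), iPrOH, 45 °C; distilled and used as a solution
Reagents that add atoms: none
Why: Amine-catalysed Mannich condensation–elimination (α-methylenation of an aldehyde), the usual access to 2-alkoxyacroleins; no stereocentre is formed.

**Step 7**
Reactants: 12 benzyl (1S,3S,4S,5R)-4-Ar-3-methoxy-5-methyl-2-oxocyclopentane-1-carboxylate; 15 2-methoxyprop-2-enal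
Product: 17 benzyl 6-endo-Ar-4-hydroxy-3,5-dimethoxy-7-exo-methyl-8-oxobicyclo[3.2.1]octane-1-carboxylate (C3/C4 epimer mixture), via Michael adduct 16 (not isolated)
Conditions: DBU (0.3 equiv), MeCN, 0 → 23 °C, slow addition of 15
Reagents that add atoms: none
Why: Base-mediated Michael–aldol annulation of a cyclic β-keto ester with an enal, a known route to 8-oxobicyclo[3.2.1]octane ketols: the C1 enolate adds to the CH2 terminus of 15 on the face anti to the adjacent C7 methyl (1,2-induction), and the C5 enolate of the same ketone then closes C4–C5 on the only face the tether can reach, which fixes C5 and makes the aryl endo and the methyl exo, while C3 and C4 form as mixtures that are removed in step 8.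

**Step 8**
Reactants: 17 benzyl 6-endo-Ar-4-hydroxy-3,5-dimethoxy-7-exo-methyl-8-oxobicyclo[3.2.1]octane-1-carboxylate
Product: 19 benzyl 6-endo-Ar-3,5-dimethoxy-7-exo-methyl-4,8-dioxobicyclo[3.2.1]oct-2-ene-1-carboxylate, via 4,8-diketone 18 (not isolated)
Conditions: IBX (excess), 4-methoxypyridine N-oxide, DMSO, 23 → 45 °C
Reagents that add atoms: none
Why: IBX oxidises the secondary alcohol and then dehydrogenates the ketone through its only possible enol (C3=C4, since C5 is quaternary), a known one-flask alcohol-to-enone conversion, so every C3/C4 isomer of 17 converges on one enone.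

**Step 9**
Reactants: 19 benzyl 6-endo-Ar-3,5-dimethoxy-7-exo-methyl-4,8-dioxobicyclo[3.2.1]oct-2-ene-1-carboxylate
Product: 20 benzyl 6-endo-Ar-8-hydroxy-3,5-dimethoxy-7-exo-methyl-4-oxobicyclo[3.2.1]oct-2-ene-1-carboxylate with the OH over the C6–C7 bridge (8-epi series)
Conditions: NaBH4, MeOH/CH2Cl2 (1:1), −78 °C
Reagents that add atoms: none
Why: Borohydride reduction under conditions that favour a strained saturated ketone over a conjugated enone; hydride should come from the open face above the flat C2–C4 enone bridge because the other face is covered by the C6–C7 bridge and the exo methyl, so the kinetic alcohol is expected to be the C8 epimer of the one needed.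

**Step 10**
Reactants: 20 benzyl 6-endo-Ar-8-hydroxy-3,5-dimethoxy-7-exo-methyl-4-oxobicyclo[3.2.1]oct-2-ene-1-carboxylate (OH over the C6–C7 bridge)
Product: 22 benzyl 6-endo-Ar-8-hydroxy-3,5-dimethoxy-7-exo-methyl-4-oxobicyclo[3.2.1]oct-2-ene-1-carboxylate with the OH over the C2–C4 bridge, via ring-opened lithium dienolate 21 (not isolated)
Conditions: LiN(SiMe3)2 (1.05 equiv), THF, −78 → 0 °C; AcOH, −78 °C
Reagents that add atoms: lithium bis(trimethylsilyl)amide, [Li+].C[Si](C)(C)[N-][Si](C)(C)C (counter-ion of 21 only)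
Why: Retro-aldol/aldol equilibration of the lithium aldolate of a β-hydroxy ketone, in which C5–C8 heterolysis gives dienolate aldehyde 21 that recloses on C5, and the equilibrium should favour the epimer whose C8 oxygen lies over the flat enone bridge and away from the exo C7 methyl, which is the configuration of the target.

**Step 11**
Reactants: 22 benzyl 6-endo-Ar-8-hydroxy-3,5-dimethoxy-7-exo-methyl-4-oxobicyclo[3.2.1]oct-2-ene-1-carboxylate (OH over the C2–C4 bridge)
Product: 23 6-endo-Ar-8-hydroxy-3,5-dimethoxy-7-exo-methyl-4-oxobicyclo[3.2.1]octane-1-carboxylic acid (C8–OH over the C2–C4 bridge; C3–OMe on the side of the C6–C7 bridge)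
Conditions: H2 (1 atm), Pd/C, EtOAc, 23 °C
Reagents that add atoms: none
Why: Heterogeneous hydrogenation that hydrogenolyses the benzyl ester and adds H2 to the C2=C3 enol ether from the convex C8 side, the concave face being closed by the C6–C7 bridge and the endo aryl group, so C3 receives H syn to C8 and its methoxy group points to the C6–C7 bridge, a kinetic result obtained before any allyl group is present.

**Step 12**
Reactants: 23 6-endo-Ar-8-hydroxy-3,5-dimethoxy-7-exo-methyl-4-oxobicyclo[3.2.1]octane-1-carboxylic acid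
Product: 25 6-endo-Ar-8-hydroxy-1-iodo-3,5-dimethoxy-7-exo-methylbicyclo[3.2.1]octan-4-one, via Barton ester 24 (not isolated)
Conditions: DCC, 1-hydroxypyridine-2(1H)-thione, CH2Cl2, 0 → 23 °C, dark; then CHI3, benzene, hν (tungsten lamp), 23 °C
Reagents that add atoms: iodoform, IC(I)I; 1-hydroxypyridine-2(1H)-thione, On1ccccc1=S (present in 24 only)
Why: Barton decarboxylative iodination, in which the thiohydroxamate ester fragments under light to the C1 bridgehead radical that abstracts iodine from CHI3; the bridgehead cannot invert, so C1 keeps its configuration.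

**Step 13**
Reactants: 25 6-endo-Ar-8-hydroxy-1-iodo-3,5-dimethoxy-7-exo-methylbicyclo[3.2.1]octan-4-one; 26 allyltributylstannane
Product: 27 1-allyl-6-endo-Ar-8-hydroxy-3,5-dimethoxy-7-exo-methylbicyclo[3.2.1]octan-4-one (silyl ether of the target)
Conditions: Bu3SnCH2CH=CH2 (excess), AIBN (cat.), benzene, 80 °C
Reagents that add atoms: none
Why: Keck radical allylation, in which the C1 bridgehead radical from the iodide adds to the stannane and the adduct expels Bu3Sn• to carry the chain under neutral conditions that leave C3 and the β-hydroxy ketone alone.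

**Step 14**
Reactants: 27 1-allyl-6-endo-Ar-8-hydroxy-3,5-dimethoxy-7-exo-methylbicyclo[3.2.1]octan-4-one
Product: 28 CNP0209708.1, (1S,3S,5S,6S,7R,8S)-1-allyl-8-hydroxy-6-(3-hydroxy-4-methoxyphenyl)-3,5-dimethoxy-7-methylbicyclo[3.2.1]octan-4-one (route locants)
Conditions: Bu4NF, AcOH, THF, 0 °C
Reagents that add atoms: none
Why: Fluoride cleavage of an aryl silyl ether, buffered with acetic acid so that neither the C3 stereocentre next to the C4 ketone nor the β-hydroxy ketone (retro-aldol) meets free base.

**Compound list**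
1 | 5-bromo-2-methoxyphenol | COc1ccc(Br)cc1O | starting material
2 | (E)-prop-1-enylboronic acid pinacol ester | C/C=C/B1OC(C)(C)C(C)(C)O1 | starting material
3 | (E)-2-methoxy-5-(prop-1-enyl)phenol | C/C=C/c1ccc(OC)c(O)c1 | intermediate
4 | tert-butyl{2-methoxy-5-[(E)-prop-1-enyl]phenoxy}dimethylsilane | C/C=C/c1ccc(OC)c(O[Si](C)(C)C(C)(C)C)c1 | intermediate
5 | methoxyacetyl chloride | COCC(=O)Cl | starting material
6 | trans-2,5-dimethylpyrrolidine (one enantiomer; hand of the auxiliary not drawn in 6–9) | CC1CCC(C)N1 | starting material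
7 | 1-(trans-2,5-dimethylpyrrolidin-1-yl)-2-methoxyethan-1-one | COCC(=O)N1C(C)CCC1C | intermediate
8 | 1-(2-methoxyethenylidene)-trans-2,5-dimethylpyrrolidinium triflate (keteniminium form of methoxyketene) | COC=C=[N+]1C(C)CCC1C.[O-]S(=O)(=O)C(F)(F)F | intermediate (not isolated)
9 | 1-[(2S,3S,4R)-3-Ar-2-methoxy-4-methylcyclobutylidene]-trans-2,5-dimethylpyrrolidinium triflate | CC1CCC(C)[N+]1=C2[C@@H](OC)[C@H](c3ccc(OC)c(O[Si](C)(C)C(C)(C)C)c3)[C@H]2C.[O-]S(=O)(=O)C(F)(F)F | intermediate (not isolated)
10 | (2S,3S,4R)-3-[3-(tert-butyldimethylsilyloxy)-4-methoxyphenyl]-2-methoxy-4-methylcyclobutan-1-one | O=C1[C@@H](OC)[C@H](c2ccc(OC)c(O[Si](C)(C)C(C)(C)C)c2)[C@H]1C | intermediate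
11 | benzyl diazoacetate | [N-]=[N+]=CC(=O)OCc1ccccc1 | starting material
12 | benzyl (1S,3S,4S,5R)-4-Ar-3-methoxy-5-methyl-2-oxocyclopentane-1-carboxylate | O=C1[C@@H](OC)[C@H](c2ccc(OC)c(O[Si](C)(C)C(C)(C)C)c2)[C@@H](C)[C@@H]1C(=O)OCc3ccccc3 | intermediate
13 | methoxyacetaldehyde | COCC=O | starting material
14 | formaldehyde | C=O | starting material
15 | 2-methoxyprop-2-enal | C=C(OC)C=O | intermediate
16 | benzyl 4-Ar-3-methoxy-1-(2-methoxy-3-oxopropyl)-5-methyl-2-oxocyclopentane-1-carboxylate, side chain trans to the 5-methyl (side-chain CH(OMe) unassigned) | O=C1[C@@H](OC)[C@H](c2ccc(OC)c(O[Si](C)(C)C(C)(C)C)c2)[C@@H](C)[C@@]1(CC(OC)C=O)C(=O)OCc3ccccc3 | intermediate (not isolated)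
17 | benzyl 6-endo-Ar-4-hydroxy-3,5-dimethoxy-7-exo-methyl-8-oxobicyclo[3.2.1]octane-1-carboxylate (C3 and C4 unassigned) | O=C(OCc3ccccc3)[C@]12CC(OC)C(O)[C@](OC)([C@H](c4ccc(OC)c(O[Si](C)(C)C(C)(C)C)c4)[C@H]1C)C2=O | intermediate
18 | benzyl 6-endo-Ar-3,5-dimethoxy-7-exo-methyl-4,8-dioxobicyclo[3.2.1]octane-1-carboxylate (C3 unassigned) | O=C(OCc3ccccc3)[C@]12CC(OC)C(=O)[C@](OC)([C@H](c4ccc(OC)c(O[Si](C)(C)C(C)(C)C)c4)[C@H]1C)C2=O | intermediate (not isolated)
19 | benzyl 6-endo-Ar-3,5-dimethoxy-7-exo-methyl-4,8-dioxobicyclo[3.2.1]oct-2-ene-1-carboxylate | O=C(OCc3ccccc3)[C@]12C=C(OC)C(=O)[C@](OC)([C@H](c4ccc(OC)c(O[Si](C)(C)C(C)(C)C)c4)[C@H]1C)C2=O | intermediate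
20 | benzyl 6-endo-Ar-8-hydroxy-3,5-dimethoxy-7-exo-methyl-4-oxobicyclo[3.2.1]oct-2-ene-1-carboxylate, OH over the C6–C7 bridge | O=C(OCc3ccccc3)[C@]12C=C(OC)C(=O)[C@](OC)([C@H](c4ccc(OC)c(O[Si](C)(C)C(C)(C)C)c4)[C@H]1C)[C@@H]2O | intermediate
21 | lithium dienolate of benzyl 6-Ar-1-formyl-3,5-dimethoxy-7-methyl-4-oxocyclohept-2-ene-1-carboxylate (C5–C8 bond opened) | O=C[C@@]1(C(=O)OCc2ccccc2)C=C(OC)C([O-])=C(OC)[C@H](c3ccc(OC)c(O[Si](C)(C)C(C)(C)C)c3)[C@H]1C.[Li+] | intermediate (not isolated)
22 | benzyl 6-endo-Ar-8-hydroxy-3,5-dimethoxy-7-exo-methyl-4-oxobicyclo[3.2.1]oct-2-ene-1-carboxylate, OH over the C2–C4 bridge | O=C(OCc3ccccc3)[C@]12C=C(OC)C(=O)[C@](OC)([C@H](c4ccc(OC)c(O[Si](C)(C)C(C)(C)C)c4)[C@H]1C)[C@H]2O | intermediate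
23 | 6-endo-Ar-8-hydroxy-3,5-dimethoxy-7-exo-methyl-4-oxobicyclo[3.2.1]octane-1-carboxylic acid (C8–OH over the C2–C4 bridge, C3–OMe toward the C6–C7 bridge) | O=C(O)[C@]12C[C@H](OC)C(=O)[C@](OC)([C@H](c3ccc(OC)c(O[Si](C)(C)C(C)(C)C)c3)[C@H]1C)[C@H]2O | intermediate
24 | 2-thioxopyridin-1(2H)-yl ester of acid 23 | S=c1ccccn1OC(=O)[C@]23C[C@H](OC)C(=O)[C@](OC)([C@H](c4ccc(OC)c(O[Si](C)(C)C(C)(C)C)c4)[C@H]2C)[C@H]3O | intermediate (not isolated)
25 | 6-endo-Ar-8-hydroxy-1-iodo-3,5-dimethoxy-7-exo-methylbicyclo[3.2.1]octan-4-one | I[C@]12C[C@H](OC)C(=O)[C@](OC)([C@H](c3ccc(OC)c(O[Si](C)(C)C(C)(C)C)c3)[C@H]1C)[C@H]2O | intermediate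
26 | allyltributylstannane | C=CC[Sn](CCCC)(CCCC)CCCC | starting material
27 | 1-allyl-6-endo-Ar-8-hydroxy-3,5-dimethoxy-7-exo-methylbicyclo[3.2.1]octan-4-one | C=CC[C@]12C[C@H](OC)C(=O)[C@](OC)([C@H](c3ccc(OC)c(O[Si](C)(C)C(C)(C)C)c3)[C@H]1C)[C@H]2O | intermediate
28 | CNP0209708.1; IUPAC numbering: (1S,3S,5S,6R,7S,8S)-8-hydroxy-7-(3-hydroxy-4-methoxyphenyl)-1,3-dimethoxy-6-methyl-5-(prop-2-enyl)bicyclo[3.2.1]octan-2-one | C=CC[C@]12C[C@H](OC)C(=O)[C@](OC)([C@H](c3ccc(OC)c(O)c3)[C@H]1C)[C@H]2O | target

**Step count and risks**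
Total steps: 14. Longest linear sequence: 12 (steps 1, 2, 4, 5, 7 to 14; steps 3 and 6 are side branches).

Most likely to fail, step 4: the benzylic cation may live long enough for the auxiliary to lose facial control, and the electron-rich alkene may oligomerise under the cationic conditions. The fallback takes absolute configuration from a resolution, not from an auxiliary. It sets out from 4: commercial N,N-dimethyl-2-methoxyacetamide is activated with Tf2O and 2,6-di-tert-butyl-4-methylpyridine to the achiral N,N-dimethyl-α-methoxyketeniminium triflate F1, which adds to 4 to give the racemic cyclobutaniminium triflate F2 and, after hydrolysis, the racemic trans,trans-cyclobutanone F3. F3 is resolved by preparative chromatography on a chiral stationary phase; the (2S,3S,4R) enantiomer is 10, where the route is rejoined.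

Second, step 10: the ring-opened aldehyde may fail to reclose (protonation of the dienolate or deformylation), or the aldolate equilibrium may not favour the wanted C8 epimer. The fallback replaces substrate and thermodynamic control by catalyst control. It sets out from 19, which is reduced at C8 with a ketoreductase selected from a screening panel (NADPH recycled with isopropanol, aqueous buffer/DMSO) for hydride delivery from the face over the C6–C7 bridge. This gives 22 directly, replaces steps 9 and 10, and makes no new compound.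

Third, step 7: 2-methoxyacrolein is a captodative, polymerisable acceptor, so the Michael addition may be slow or poorly face-selective at C1 and the aldol may stall at the open adduct. The fallback sets out from 12 and uses acrolein, the well-precedented partner, under the same base to give benzyl 6-endo-Ar-4-hydroxy-5-methoxy-7-exo-methyl-8-oxobicyclo[3.2.1]octane-1-carboxylate F4. IBX oxidation gives the 4,8-dione F5. SeO2 in aqueous dioxane oxidises the only α-CH2 of the C4 ketone (C3) to the 3,4-dione, which exists as the 3-hydroxy-2-en-4-one (diosphenol) F6 because the other enol is barred by the bridgehead C5. O-methylation with MeI and K2CO3 in acetone gives 19, where the route is rejoined.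

**Further compounds**
F1 | step 4 | N,N-dimethyl-α-methoxyketeniminium triflate | COC=C=[N+](C)C.[O-]S(=O)(=O)C(F)(F)F
F2 | step 4 | racemic N-(3-Ar-2-methoxy-4-methylcyclobutylidene)-N-methylmethanaminium triflate (2,3-trans-3,4-trans; both enantiomers written) | C[N+](C)=C1[C@@H](OC)[C@H](c2ccc(OC)c(O[Si](C)(C)C(C)(C)C)c2)[C@H]1C.C[N+](C)=C1[C@H](OC)[C@@H](c2ccc(OC)c(O[Si](C)(C)C(C)(C)C)c2)[C@@H]1C.[O-]S(=O)(=O)C(F)(F)F.[O-]S(=O)(=O)C(F)(F)F
F3 | step 4 | racemic 3-Ar-2-methoxy-4-methylcyclobutan-1-one (2,3-trans-3,4-trans; both enantiomers written) | O=C1[C@@H](OC)[C@H](c2ccc(OC)c(O[Si](C)(C)C(C)(C)C)c2)[C@H]1C.O=C1[C@H](OC)[C@@H](c2ccc(OC)c(O[Si](C)(C)C(C)(C)C)c2)[C@@H]1C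
F0 | step 10 | none | none
F4 | step 7 | benzyl 6-endo-Ar-4-hydroxy-5-methoxy-7-exo-methyl-8-oxobicyclo[3.2.1]octane-1-carboxylate (C4 unassigned) | O=C(OCc3ccccc3)[C@]12CCC(O)[C@](OC)([C@H](c4ccc(OC)c(O[Si](C)(C)C(C)(C)C)c4)[C@H]1C)C2=O
F5 | step 7 | benzyl 6-endo-Ar-5-methoxy-7-exo-methyl-4,8-dioxobicyclo[3.2.1]octane-1-carboxylate | O=C(OCc3ccccc3)[C@]12CCC(=O)[C@](OC)([C@H](c4ccc(OC)c(O[Si](C)(C)C(C)(C)C)c4)[C@H]1C)C2=O
F6 | step 7 | benzyl 6-endo-Ar-3-hydroxy-5-methoxy-7-exo-methyl-4,8-dioxobicyclo[3.2.1]oct-2-ene-1-carboxylate | O=C(OCc3ccccc3)[C@]12C=C(O)C(=O)[C@](OC)([C@H](c4ccc(OC)c(O[Si](C)(C)C(C)(C)C)c4)[C@H]1C)C2=O
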